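**Retrosynthetic overview**
1. The target is reached from the macrocyclic C3 ketone by a final reagent-controlled CBS reduction; the 1,10-oxirane (last ring formed) comes from peracid epoxidation of the 1(10)E-olefin.
2. The ten-membered carbocycle is closed at C3–C4 by an intramolecular Nozaki–Hiyama–Kishi reaction of a (Z)-vinyl iodide with an aldehyde.
3. The seco compound comes from a late zinc Barbier union at C7–C8 of two halves of similar size: bromomethyl butenolide fragment A (C4–C7, C11–C13, C15) and aldehyde fragment B (C8–C10, C14, C1–C3). This step also creates the α-methylene lactone; C8 is then esterified with inversion (Mitsunobu) by epoxy acid fragment C.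
4. Fragment A comes from (S)-5-(hydroxymethyl)butyrolactone (iodo-Wittig, selenium-based hydroxymethylation/desaturation), fragment B from but-3-yn-1-ol (Negishi carboalumination/ethylene oxide), fragment C from tiglic aldehyde (Sharpless epoxidation).
5. Ring order: γ-lactone (chiral pool) → side-chain oxirane → ten-membered ring → 1,10-oxirane.

Assumption: macrocycles are named with germacrane numbering (C1–C10 ring, C11–C13 lactone carbons, C14 on C10, C15 on C4), in which the target is (1R,3S,4Z,6R,7R,8R,10R) with a (2R,3S)-epoxy ester; C3-epimer mixtures are drawn without a descriptor at C3.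

**Fragment A**

Step 1
Reactants: 1 (5S)-5-(hydroxymethyl)oxolan-2-one
Product: 2 (2S)-5-oxooxolane-2-carbaldehyde
Conditions: IBX, EtOAc, 80 °C
Reagents that add atoms: none
Why: Neutral IBX oxidation of the primary alcohol stops at the aldehyde and leaves the lactone and the chiral-pool stereocentre (future C6) untouched.

Step 2
Reactants: 2 (2S)-5-oxooxolane-2-carbaldehyde
Product: 3 (5S)-5-[(1Z)-2-iodoprop-1-en-1-yl]oxolan-2-one
Conditions: [Ph3PCH(I)CH3]I, NaN(SiMe3)2, THF, −78 °C; then 2, −78 to −20 °C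
Reagents that add atoms: (1-iodoethyl)triphenylphosphonium iodide, CC(I)[P+](c1ccccc1)(c1ccccc1)c1ccccc1.[I-]
Why: Zhao-type iodo-Wittig olefination is kinetically Z-selective (iodine cis to the lactone carbon), which fixes the future C4=C5 geometry, and the low temperature keeps the α-oxygenated aldehyde from epimerising.

Step 3
Reactants: 3 (5S)-5-[(1Z)-2-iodoprop-1-en-1-yl]oxolan-2-one
Product: 5 (5S)-5-[(1Z)-2-iodoprop-1-en-1-yl]-3-(phenylselanyl)oxolan-2-one (C3 epimers), via lactone lithium enolate 4 (not isolated)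
Conditions: LiN(SiMe3)2, THF, −78 °C; then PhSeBr, −78 °C
Reagents that add atoms: benzeneselenenyl bromide, Br[Se]c1ccccc1
Why: Enolate selenenylation of the lactone; the new α-centre is destroyed again in step 5, and the hindered amide base at −78 °C does not touch the vinyl iodide.

Step 4
Reactants: 5 (5S)-5-[(1Z)-2-iodoprop-1-en-1-yl]-3-(phenylselanyl)oxolan-2-one
Product: 7 (5S)-3-(hydroxymethyl)-5-[(1Z)-2-iodoprop-1-en-1-yl]-3-(phenylselanyl)oxolan-2-one (C3 epimers), via selenolactone lithium enolate 6 (not isolated)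
Conditions: LiN(SiMe3)2, THF, −78 °C; then HCHO (gas), −78 to −40 °C; AcOH quench
Reagents that add atoms: formaldehyde, C=O
Why: Aldol addition of the selenium-stabilised enolate to monomeric formaldehyde installs C13; no lasting stereocentre is formed.

Step 5
Reactants: 7 (5S)-3-(hydroxymethyl)-5-[(1Z)-2-iodoprop-1-en-1-yl]-3-(phenylselanyl)oxolan-2-one
Product: 9 (5S)-3-(hydroxymethyl)-5-[(1Z)-2-iodoprop-1-en-1-yl]furan-2(5H)-one, via selenoxide 8 (not isolated)
Conditions: 30% aq. H2O2, pyridine, CH2Cl2, 0 °C to rt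
Reagents that add atoms: none
Why: Selenide oxidation followed by selenoxide syn-elimination toward the ring CH2 (elimination toward the hydroxyl-bearing carbon is disfavoured) gives the α-(hydroxymethyl)butenolide under neutral conditions.

Step 6
Reactants: 9 (5S)-3-(hydroxymethyl)-5-[(1Z)-2-iodoprop-1-en-1-yl]furan-2(5H)-one
Product: 10 (5S)-3-(bromomethyl)-5-[(1Z)-2-iodoprop-1-en-1-yl]furan-2(5H)-one
Conditions: CBr4, PPh3, CH2Cl2, 0 °C
Reagents that add atoms: carbon tetrabromide, BrC(Br)(Br)Br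
Why: Appel bromination of the primary allylic alcohol is neutral and tolerates the vinyl iodide and the acidic γ-position of the butenolide.

**Fragment B**

Step 7
Reactants: 11 but-3-yn-1-ol
Product: 12 tert-butyl(but-3-yn-1-yloxy)dimethylsilane
Conditions: TBSCl, imidazole, DMF, rt
Reagents that add atoms: tert-butyl(chloro)dimethylsilane, CC(C)(C)[Si](C)(C)Cl
Why: Standard silylation protects the future C8 oxygen for the carbometalation.

Step 8
Reactants: 12 tert-butyl(but-3-yn-1-yloxy)dimethylsilane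
Product: 15 (3E)-6-{[tert-butyl(dimethyl)silyl]oxy}-4-methylhex-3-en-1-ol, via alkenyldimethylalane 13 (not isolated), via lithium alkenylalanate 14 (not isolated)
Conditions: AlMe3, Cp2ZrCl2 (20 mol %), CH2Cl2, 0 °C to rt; n-BuLi, THF/hexane, −78 °C; ethylene oxide, −78 °C to rt; aqueous work-up
Reagents that add atoms: trimethylaluminium, C[Al](C)C; ethylene oxide, C1CO1
Why: Negishi zirconium-catalysed carboalumination adds methyl and aluminium syn across the alkyne, which sets the E trisubstituted C1=C10 olefin, and the derived alanate opens ethylene oxide with retention to add C2–C3.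

Step 9
Reactants: 15 (3E)-6-{[tert-butyl(dimethyl)silyl]oxy}-4-methylhex-3-en-1-ol
Product: 16 tert-butyl({(3E)-6-[(4-methoxyphenyl)methoxy]-3-methylhex-3-en-1-yl}oxy)dimethylsilane
Conditions: NaH, 4-methoxybenzyl chloride, Bu4NI (cat.), THF/DMF, 0 °C to rt
Reagents that add atoms: 4-methoxybenzyl chloride, COc1ccc(CCl)cc1
Why: Williamson etherification gives a PMB ether on the C3 oxygen that is orthogonal to the silyl ether and later removable under neutral oxidative conditions.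

Step 10
Reactants: 16 tert-butyl({(3E)-6-[(4-methoxyphenyl)methoxy]-3-methylhex-3-en-1-yl}oxy)dimethylsilane
Product: 17 (3E)-6-[(4-methoxyphenyl)methoxy]-3-methylhex-3-en-1-ol
Conditions: camphorsulfonic acid (10 mol %), MeOH/CH2Cl2, 0 °C
Reagents that add atoms: none
Why: Acid-catalysed methanolysis removes the primary silyl ether while the PMB ether and the olefin are stable.

Step 11
Reactants: 17 (3E)-6-[(4-methoxyphenyl)methoxy]-3-methylhex-3-en-1-ol
Product: 18 (3E)-6-[(4-methoxyphenyl)methoxy]-3-methylhex-3-enal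
Conditions: IBX, DMSO/THF, rt
Reagents that add atoms: none
Why: Neutral IBX oxidation gives the β,γ-unsaturated aldehyde without moving the olefin into conjugation; it is used directly.

**Fragment C**

Step 12
Reactants: 19 (2E)-2-methylbut-2-enal
Product: 20 (2E)-2-methylbut-2-en-1-ol
Conditions: NaBH4, CeCl3·7H2O, MeOH, 0 °C
Reagents that add atoms: none
Why: Luche reduction gives clean 1,2-reduction of the enal with retention of the E olefin.

Step 13
Reactants: 20 (2E)-2-methylbut-2-en-1-ol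
Product: 21 [(2S,3S)-2,3-dimethyloxiran-2-yl]methanol
Conditions: Ti(OiPr)4 (10 mol %), L-(+)-diethyl tartrate (12 mol %), t-BuOOH, 4 Å molecular sieves, CH2Cl2, −20 °C
Reagents that add atoms: tert-butyl hydroperoxide, CC(C)(C)OO
Why: Sharpless asymmetric epoxidation with the L-(+)-tartrate delivers oxygen to the face that gives the (2S,3S)-epoxy alcohol, setting both side-chain stereocentres (cis methyls follow from the E olefin).

Step 14
Reactants: 21 [(2S,3S)-2,3-dimethyloxiran-2-yl]methanol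
Product: 22 (2R,3S)-2,3-dimethyloxirane-2-carboxylic acid
Conditions: RuCl3·xH2O (2 mol %), NaIO4, CCl4/MeCN/H2O, rt
Reagents that add atoms: water, O
Why: Sharpless ruthenium tetroxide oxidation takes the epoxy alcohol to the glycidic acid without opening the oxirane; C2 becomes R only through the change in CIP priorities.

**Union and endgame**

Step 15
Reactants: 10 (5S)-3-(bromomethyl)-5-[(1Z)-2-iodoprop-1-en-1-yl]furan-2(5H)-one; 18 (3E)-6-[(4-methoxyphenyl)methoxy]-3-methylhex-3-enal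
Product: 24 (4R,5S)-4-{(1S,3E)-1-hydroxy-6-[(4-methoxyphenyl)methoxy]-3-methylhex-3-en-1-yl}-5-[(1Z)-2-iodoprop-1-en-1-yl]-3-methylideneoxolan-2-one, via allylzinc bromide 23 (not isolated)
Conditions: Zn dust, THF/sat. aq. NH4Cl, rt
Reagents that add atoms: none
Why: Barbier allylation through the γ-carbon (C7) of the allylzinc forms C7–C8 and the exocyclic methylene at once; attack anti to the C6 alkenyl group gives the 6,7-trans lactone, and the chair Zimmerman–Traxler transition state with the aldehyde chain equatorial gives the 7,8-anti (8S) alcohol, while the vinyl iodide is inert to zinc.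

Step 16
Reactants: 24 (4R,5S)-4-{(1S,3E)-1-hydroxy-6-[(4-methoxyphenyl)methoxy]-3-methylhex-3-en-1-yl}-5-[(1Z)-2-iodoprop-1-en-1-yl]-3-methylideneoxolan-2-one; 22 (2R,3S)-2,3-dimethyloxirane-2-carboxylic acid
Product: 25 (1R,3E)-1-{(2S,3R)-2-[(1Z)-2-iodoprop-1-en-1-yl]-4-methylidene-5-oxooxolan-3-yl}-6-[(4-methoxyphenyl)methoxy]-3-methylhex-3-en-1-yl (2R,3S)-2,3-dimethyloxirane-2-carboxylate
Conditions: PPh3, DIAD, toluene, 0 °C to rt (betaine preformed)
Reagents that add atoms: none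
Why: Mitsunobu esterification displaces the activated C8 oxygen by the acidic glycidic carboxylate in an SN2 reaction, so C8 is inverted from S to the required R while the side chain is attached.

Step 17
Reactants: 25 (1R,3E)-1-{(2S,3R)-2-[(1Z)-2-iodoprop-1-en-1-yl]-4-methylidene-5-oxooxolan-3-yl}-6-[(4-methoxyphenyl)methoxy]-3-methylhex-3-en-1-yl (2R,3S)-2,3-dimethyloxirane-2-carboxylate
Product: 26 (1R,3E)-6-hydroxy-1-{(2S,3R)-2-[(1Z)-2-iodoprop-1-en-1-yl]-4-methylidene-5-oxooxolan-3-yl}-3-methylhex-3-en-1-yl (2R,3S)-2,3-dimethyloxirane-2-carboxylate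
Conditions: DDQ, CH2Cl2/pH 7 buffer, 0 °C
Reagents that add atoms: none
Why: Oxidative PMB cleavage is neutral and leaves the methylene lactone, epoxy ester, vinyl iodide and olefin intact.

Step 18
Reactants: 26 (1R,3E)-6-hydroxy-1-{(2S,3R)-2-[(1Z)-2-iodoprop-1-en-1-yl]-4-methylidene-5-oxooxolan-3-yl}-3-methylhex-3-en-1-yl (2R,3S)-2,3-dimethyloxirane-2-carboxylate
Product: 27 (1R,3E)-1-{(2S,3R)-2-[(1Z)-2-iodoprop-1-en-1-yl]-4-methylidene-5-oxooxolan-3-yl}-3-methyl-6-oxohex-3-en-1-yl (2R,3S)-2,3-dimethyloxirane-2-carboxylate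
Conditions: IBX, DMSO/THF, rt
Reagents that add atoms: none
Why: Neutral IBX oxidation gives the sensitive β,γ-unsaturated C3 aldehyde, which is cyclised without storage.

Step 19
Reactants: 27 (1R,3E)-1-{(2S,3R)-2-[(1Z)-2-iodoprop-1-en-1-yl]-4-methylidene-5-oxooxolan-3-yl}-3-methyl-6-oxohex-3-en-1-yl (2R,3S)-2,3-dimethyloxirane-2-carboxylate
Product: 29 (1(10)E,4Z,6R,7R,8R)-3-hydroxygermacra-1(10),4,11(13)-trien-12,6-olid-8-yl (2R,3S)-2,3-dimethyloxirane-2-carboxylate (C3 epimers), via alkenylchromium dichloride 28 (not isolated)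
Conditions: CrCl2 (10 equiv), NiCl2 (2 mol %), degassed DMSO/THF, 2 mM, rt
Reagents that add atoms: none
Why: Intramolecular Nozaki–Hiyama–Kishi addition of the alkenylchromium to the aldehyde closes the ten-membered ring at C3–C4 with retention of the Z olefin and tolerates esters, lactone and oxirane; the C3 configuration is not relied on because both epimers converge in step 20.

Step 20
Reactants: 29 (1(10)E,4Z,6R,7R,8R)-3-hydroxygermacra-1(10),4,11(13)-trien-12,6-olid-8-yl (2R,3S)-2,3-dimethyloxirane-2-carboxylate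
Product: 30 (1(10)E,4Z,6R,7R,8R)-3-oxogermacra-1(10),4,11(13)-trien-12,6-olid-8-yl (2R,3S)-2,3-dimethyloxirane-2-carboxylate
Conditions: IBX, DMSO/THF, rt
Reagents that add atoms: none
Why: Oxidation of the allylic alcohol erases the uncontrolled C3 centre and turns C4=C5 into an electron-poor enone whose Z geometry is locked by the ring.

Step 21
Reactants: 30 (1(10)E,4Z,6R,7R,8R)-3-oxogermacra-1(10),4,11(13)-trien-12,6-olid-8-yl (2R,3S)-2,3-dimethyloxirane-2-carboxylate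
Product: 31 (1R,4Z,6R,7R,8R,10R)-1,10-epoxy-3-oxogermacra-4,11(13)-dien-12,6-olid-8-yl (2R,3S)-2,3-dimethyloxirane-2-carboxylate
Conditions: mCPBA, CH2Cl2/aq. NaHCO3, 0 °C
Reagents that add atoms: 3-chloroperbenzoic acid, OOC(=O)c1cccc(Cl)c1
Why: Prilezhaev epoxidation attacks only the electron-rich 1(10) olefin (enone and acrylate olefins are deactivated); attack on the outer face of the E olefin, as is usual for germacranolide 1(10)-olefins, is expected to give the (1R,10R)-oxirane, and this facial selectivity is substrate-controlled and not secured in advance.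

Step 22
Reactants: 31 (1R,4Z,6R,7R,8R,10R)-1,10-epoxy-3-oxogermacra-4,11(13)-dien-12,6-olid-8-yl (2R,3S)-2,3-dimethyloxirane-2-carboxylate
Product: 32 (1R,3S,4Z,6R,7R,8R,10R)-1,10-epoxy-3-hydroxygermacra-4,11(13)-dien-12,6-olid-8-yl (2R,3S)-2,3-dimethyloxirane-2-carboxylate
Conditions: (R)-2-methyl-CBS-oxazaborolidine (1 equiv), catecholborane, toluene, −78 °C; MeOH quench
Reagents that add atoms: none
Why: Corey–Bakshi–Shibata reduction is a reagent-controlled 1,2-reduction of the enone (alkenyl C4 as the large group), and the (R)-catalyst gives the (3S)-allylic alcohol while lactone, esters, oxiranes and the methylene lactone are left alone at −78 °C.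

**Compound list**
1 | (5S)-5-(hydroxymethyl)oxolan-2-one | OC[C@@H]1CCC(=O)O1 | starting material
2 | (2S)-5-oxooxolane-2-carbaldehyde | O=C[C@@H]1CCC(=O)O1 | intermediate
3 | (5S)-5-[(1Z)-2-iodoprop-1-en-1-yl]oxolan-2-one | C/C(I)=C/[C@@H]1CCC(=O)O1 | intermediate
4 | lactone lithium enolate: lithium (5S)-5-[(1Z)-2-iodoprop-1-en-1-yl]-4,5-dihydrofuran-2-olate | C/C(I)=C/[C@@H]1CC=C([O-])O1.[Li+] | intermediate
5 | (5S)-5-[(1Z)-2-iodoprop-1-en-1-yl]-3-(phenylselanyl)oxolan-2-one (C3 epimers) | C/C(I)=C/[C@@H]1CC([Se]c2ccccc2)C(=O)O1 | intermediate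
6 | selenolactone lithium enolate: lithium (5S)-5-[(1Z)-2-iodoprop-1-en-1-yl]-3-(phenylselanyl)-4,5-dihydrofuran-2-olate | C/C(I)=C/[C@@H]1CC([Se]c2ccccc2)=C([O-])O1.[Li+] | intermediate
7 | (5S)-3-(hydroxymethyl)-5-[(1Z)-2-iodoprop-1-en-1-yl]-3-(phenylselanyl)oxolan-2-one (C3 epimers) | C/C(I)=C/[C@@H]1CC(CO)([Se]c2ccccc2)C(=O)O1 | intermediate
8 | selenoxide: (5S)-3-(hydroxymethyl)-5-[(1Z)-2-iodoprop-1-en-1-yl]-3-(phenylseleninyl)oxolan-2-one | C/C(I)=C/[C@@H]1CC(CO)([Se](=O)c2ccccc2)C(=O)O1 | intermediate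
9 | (5S)-3-(hydroxymethyl)-5-[(1Z)-2-iodoprop-1-en-1-yl]furan-2(5H)-one | C/C(I)=C/[C@@H]1C=C(CO)C(=O)O1 | intermediate
10 | (5S)-3-(bromomethyl)-5-[(1Z)-2-iodoprop-1-en-1-yl]furan-2(5H)-one | C/C(I)=C/[C@@H]1C=C(CBr)C(=O)O1 | intermediate
11 | but-3-yn-1-ol | C#CCCO | starting material
12 | tert-butyl(but-3-yn-1-yloxy)dimethylsilane | C#CCCO[Si](C)(C)C(C)(C)C | intermediate
13 | alkenyldimethylalane: [(1E)-4-{[tert-butyl(dimethyl)silyl]oxy}-2-methylbut-1-en-1-yl]dimethylalane | C[Al](C)/C=C(\C)CCO[Si](C)(C)C(C)(C)C | intermediate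
14 | lithium alkenylalanate: lithium butyl[(1E)-4-{[tert-butyl(dimethyl)silyl]oxy}-2-methylbut-1-en-1-yl]dimethylalanate | [Li+].CCCC[Al-](C)(C)/C=C(\C)CCO[Si](C)(C)C(C)(C)C | intermediate
15 | (3E)-6-{[tert-butyl(dimethyl)silyl]oxy}-4-methylhex-3-en-1-ol | OCC/C=C(\C)CCO[Si](C)(C)C(C)(C)C | intermediate
16 | tert-butyl({(3E)-6-[(4-methoxyphenyl)methoxy]-3-methylhex-3-en-1-yl}oxy)dimethylsilane | COc1ccc(COCC/C=C(\C)CCO[Si](C)(C)C(C)(C)C)cc1 | intermediate
17 | (3E)-6-[(4-methoxyphenyl)methoxy]-3-methylhex-3-en-1-ol | COc1ccc(COCC/C=C(\C)CCO)cc1 | intermediate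
18 | (3E)-6-[(4-methoxyphenyl)methoxy]-3-methylhex-3-enal | COc1ccc(COCC/C=C(\C)CC=O)cc1 | intermediate
19 | (2E)-2-methylbut-2-enal | C/C=C(\C)C=O | starting material
20 | (2E)-2-methylbut-2-en-1-ol | C/C=C(\C)CO | intermediate
21 | [(2S,3S)-2,3-dimethyloxiran-2-yl]methanol | OC[C@]1(C)O[C@H]1C | intermediate
22 | (2R,3S)-2,3-dimethyloxirane-2-carboxylic acid | OC(=O)[C@]1(C)O[C@H]1C | intermediate
23 | allylzinc bromide: bromo{[(5S)-5-[(1Z)-2-iodoprop-1-en-1-yl]-2-oxo-2,5-dihydrofuran-3-yl]methyl}zinc | C/C(I)=C/[C@@H]1C=C(C[Zn]Br)C(=O)O1 | intermediate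
24 | (4R,5S)-4-{(1S,3E)-1-hydroxy-6-[(4-methoxyphenyl)methoxy]-3-methylhex-3-en-1-yl}-5-[(1Z)-2-iodoprop-1-en-1-yl]-3-methylideneoxolan-2-one | C=C1C(=O)O[C@H](/C=C(/C)I)[C@H]1[C@@H](O)C/C(C)=C/CCOCc1ccc(OC)cc1 | intermediate
25 | (1R,3E)-1-{(2S,3R)-2-[(1Z)-2-iodoprop-1-en-1-yl]-4-methylidene-5-oxooxolan-3-yl}-6-[(4-methoxyphenyl)methoxy]-3-methylhex-3-en-1-yl (2R,3S)-2,3-dimethyloxirane-2-carboxylate | C=C1C(=O)O[C@H](/C=C(/C)I)[C@H]1[C@H](OC(=O)[C@]2(C)O[C@H]2C)C/C(C)=C/CCOCc1ccc(OC)cc1 | intermediate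
26 | (1R,3E)-6-hydroxy-1-{(2S,3R)-2-[(1Z)-2-iodoprop-1-en-1-yl]-4-methylidene-5-oxooxolan-3-yl}-3-methylhex-3-en-1-yl (2R,3S)-2,3-dimethyloxirane-2-carboxylate | C=C1C(=O)O[C@H](/C=C(/C)I)[C@H]1[C@H](OC(=O)[C@]2(C)O[C@H]2C)C/C(C)=C/CCO | intermediate
27 | (1R,3E)-1-{(2S,3R)-2-[(1Z)-2-iodoprop-1-en-1-yl]-4-methylidene-5-oxooxolan-3-yl}-3-methyl-6-oxohex-3-en-1-yl (2R,3S)-2,3-dimethyloxirane-2-carboxylate | C=C1C(=O)O[C@H](/C=C(/C)I)[C@H]1[C@H](OC(=O)[C@]2(C)O[C@H]2C)C/C(C)=C/CC=O | intermediate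
28 | alkenylchromium dichloride derived from 27 (chromium in place of iodine) | C=C1C(=O)O[C@H](/C=C(/C)[Cr](Cl)Cl)[C@H]1[C@H](OC(=O)[C@]2(C)O[C@H]2C)C/C(C)=C/CC=O | intermediate
29 | (1(10)E,4Z,6R,7R,8R)-3-hydroxygermacra-1(10),4,11(13)-trien-12,6-olid-8-yl (2R,3S)-2,3-dimethyloxirane-2-carboxylate (C3 epimers) | C=C1C(=O)O[C@@H]2/C=C(/C)C(O)C/C=C(\C)C[C@@H](OC(=O)[C@]3(C)O[C@H]3C)[C@@H]12 | intermediate
30 | (1(10)E,4Z,6R,7R,8R)-3-oxogermacra-1(10),4,11(13)-trien-12,6-olid-8-yl (2R,3S)-2,3-dimethyloxirane-2-carboxylate | C=C1C(=O)O[C@@H]2/C=C(/C)C(=O)C/C=C(\C)C[C@@H](OC(=O)[C@]3(C)O[C@H]3C)[C@@H]12 | intermediate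
31 | (1R,4Z,6R,7R,8R,10R)-1,10-epoxy-3-oxogermacra-4,11(13)-dien-12,6-olid-8-yl (2R,3S)-2,3-dimethyloxirane-2-carboxylate | C=C1C(=O)O[C@@H]2/C=C(/C)C(=O)C[C@H]3O[C@]3(C)C[C@@H](OC(=O)[C@]3(C)O[C@H]3C)[C@@H]12 | intermediate
32 | (1R,3S,4Z,6R,7R,8R,10R)-1,10-epoxy-3-hydroxygermacra-4,11(13)-dien-12,6-olid-8-yl (2R,3S)-2,3-dimethyloxirane-2-carboxylate | C=C1C(=O)O[C@@H]2/C=C(/C)[C@@H](O)C[C@H]3O[C@]3(C)C[C@@H](OC(=O)[C@]3(C)O[C@H]3C)[C@@H]12 | target

**Step count**
Total: 22 steps (fragment A 6, fragment B 5, fragment C 3, union and endgame 8).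
Longest linear sequence: 14 steps (steps 1–6, then 15–22).

**Steps most likely to fail, with fallbacks**

Step 16 (Mitsunobu inversion at the hindered C8 alcohol; it also depends on the 8S selectivity of step 15, and elimination toward C7 may compete). The fallback sets out from 24 and comes back at 25, replacing the SN2 inversion by an oxidation–reduction inversion and a retentive acylation. IBX in DMSO oxidises 24 to the C8 ketone (4S,5S)-5-[(1Z)-2-iodoprop-1-en-1-yl]-4-{(3E)-6-[(4-methoxyphenyl)methoxy]-3-methylhex-3-enoyl}-3-methylideneoxolan-2-one F1. Reduction of F1 with the (S)-enantiomer of the CBS catalyst and catecholborane at −78 °C (branched C7 as the large group) gives the (8R)-alcohol (4R,5S)-4-{(1R,3E)-1-hydroxy-6-[(4-methoxyphenyl)methoxy]-3-methylhex-3-en-1-yl}-5-[(1Z)-2-iodoprop-1-en-1-yl]-3-methylideneoxolan-2-one F2. Yamaguchi esterification of F2 with 22 (2,4,6-trichlorobenzoyl chloride, Et3N, DMAP, toluene) then gives 25 with retention.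

Step 19 (ten-membered ring closure; the glycidic ester and the bulky C8 acyloxy chain may interfere with the chromium chemistry or the cyclisation). The fallback sets out from 24 and comes back at 30, closing the ring before the side chain is attached. DDQ converts 24 to the iodo diol (4R,5S)-4-[(1S,3E)-1,6-dihydroxy-3-methylhex-3-en-1-yl]-5-[(1Z)-2-iodoprop-1-en-1-yl]-3-methylideneoxolan-2-one F3. Selective oxidation of the primary alcohol (TEMPO cat., PhI(OAc)2, CH2Cl2) gives the hydroxy aldehyde (3E,6S)-6-hydroxy-6-{(2S,3R)-2-[(1Z)-2-iodoprop-1-en-1-yl]-4-methylidene-5-oxooxolan-3-yl}-4-methylhex-3-enal F4. Nozaki–Hiyama–Kishi closure (CrCl2, NiCl2 cat., DMSO, high dilution) gives the macrocyclic diol (1(10)E,4Z,6R,7R,8S)-3,8-dihydroxygermacra-1(10),4,11(13)-trien-12,6-olide F5 as C3 epimers. MnO2 oxidises only the allylic C3 alcohol to the hydroxy dienone (1(10)E,4Z,6R,7R,8S)-8-hydroxy-3-oxogermacra-1(10),4,11(13)-trien-12,6-olide F6. Mitsunobu esterification of F6 with 22 (PPh3, DIAD) inverts C8 and gives 30.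

Step 21 (facial selectivity of the macrocyclic epoxidation is substrate-controlled and uncertain). The fallback sets out from 25 and comes back at 31, installing the oxirane under reagent control before ring closure. Shi epoxidation of 25 (D-fructose-derived Shi ketone 30 mol %, KHSO5 as Oxone, K2CO3, MeCN/dimethoxymethane/aq. buffer pH 10.5, 0 °C) attacks only the electron-rich trisubstituted olefin and gives the (R,R)-epoxide (1R)-1-{(2S,3R)-2-[(1Z)-2-iodoprop-1-en-1-yl]-4-methylidene-5-oxooxolan-3-yl}-2-[(2R,3R)-3-{2-[(4-methoxyphenyl)methoxy]ethyl}-2-methyloxiran-2-yl]ethyl (2R,3S)-2,3-dimethyloxirane-2-carboxylate F7. DDQ gives the epoxy alcohol (1R)-2-[(2R,3R)-3-(2-hydroxyethyl)-2-methyloxiran-2-yl]-1-{(2S,3R)-2-[(1Z)-2-iodoprop-1-en-1-yl]-4-methylidene-5-oxooxolan-3-yl}ethyl (2R,3S)-2,3-dimethyloxirane-2-carboxylate F8. IBX gives the epoxy aldehyde (1R)-1-{(2S,3R)-2-[(1Z)-2-iodoprop-1-en-1-yl]-4-methylidene-5-oxooxolan-3-yl}-2-[(2R,3R)-2-methyl-3-(2-oxoethyl)oxiran-2-yl]ethyl (2R,3S)-2,3-dimethyloxirane-2-carboxylate F9, used cold and at once. Nozaki–Hiyama–Kishi closure gives the macrocyclic epoxy alcohol (1R,4Z,6R,7R,8R,10R)-1,10-epoxy-3-hydroxygermacra-4,11(13)-dien-12,6-olid-8-yl (2R,3S)-2,3-dimethyloxirane-2-carboxylate F10 as C3 epimers, and IBX oxidation of F10 gives 31.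

**Further compounds**
F1 | step 16 | (4S,5S)-5-[(1Z)-2-iodoprop-1-en-1-yl]-4-{(3E)-6-[(4-methoxyphenyl)methoxy]-3-methylhex-3-enoyl}-3-methylideneoxolan-2-one | C=C1C(=O)O[C@H](/C=C(/C)I)[C@H]1C(=O)C/C(C)=C/CCOCc1ccc(OC)cc1
F2 | step 16 | (4R,5S)-4-{(1R,3E)-1-hydroxy-6-[(4-methoxyphenyl)methoxy]-3-methylhex-3-en-1-yl}-5-[(1Z)-2-iodoprop-1-en-1-yl]-3-methylideneoxolan-2-one | C=C1C(=O)O[C@H](/C=C(/C)I)[C@H]1[C@H](O)C/C(C)=C/CCOCc1ccc(OC)cc1
F3 | step 19 | (4R,5S)-4-[(1S,3E)-1,6-dihydroxy-3-methylhex-3-en-1-yl]-5-[(1Z)-2-iodoprop-1-en-1-yl]-3-methylideneoxolan-2-one | C=C1C(=O)O[C@H](/C=C(/C)I)[C@H]1[C@@H](O)C/C(C)=C/CCO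
F4 | step 19 | (3E,6S)-6-hydroxy-6-{(2S,3R)-2-[(1Z)-2-iodoprop-1-en-1-yl]-4-methylidene-5-oxooxolan-3-yl}-4-methylhex-3-enal | C=C1C(=O)O[C@H](/C=C(/C)I)[C@H]1[C@@H](O)C/C(C)=C/CC=O
F5 | step 19 | (1(10)E,4Z,6R,7R,8S)-3,8-dihydroxygermacra-1(10),4,11(13)-trien-12,6-olide (C3 epimers) | C=C1C(=O)O[C@@H]2/C=C(/C)C(O)C/C=C(\C)C[C@H](O)[C@@H]12
F6 | step 19 | (1(10)E,4Z,6R,7R,8S)-8-hydroxy-3-oxogermacra-1(10),4,11(13)-trien-12,6-olide | C=C1C(=O)O[C@@H]2/C=C(/C)C(=O)C/C=C(\C)C[C@H](O)[C@@H]12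
F7 | step 21 | (1R)-1-{(2S,3R)-2-[(1Z)-2-iodoprop-1-en-1-yl]-4-methylidene-5-oxooxolan-3-yl}-2-[(2R,3R)-3-{2-[(4-methoxyphenyl)methoxy]ethyl}-2-methyloxiran-2-yl]ethyl (2R,3S)-2,3-dimethyloxirane-2-carboxylate | C=C1C(=O)O[C@H](/C=C(/C)I)[C@H]1[C@H](OC(=O)[C@]2(C)O[C@H]2C)C[C@@]2(C)O[C@@H]2CCOCc1ccc(OC)cc1
F8 | step 21 | (1R)-2-[(2R,3R)-3-(2-hydroxyethyl)-2-methyloxiran-2-yl]-1-{(2S,3R)-2-[(1Z)-2-iodoprop-1-en-1-yl]-4-methylidene-5-oxooxolan-3-yl}ethyl (2R,3S)-2,3-dimethyloxirane-2-carboxylate | C=C1C(=O)O[C@H](/C=C(/C)I)[C@H]1[C@H](OC(=O)[C@]2(C)O[C@H]2C)C[C@@]2(C)O[C@@H]2CCO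
F9 | step 21 | (1R)-1-{(2S,3R)-2-[(1Z)-2-iodoprop-1-en-1-yl]-4-methylidene-5-oxooxolan-3-yl}-2-[(2R,3R)-2-methyl-3-(2-oxoethyl)oxiran-2-yl]ethyl (2R,3S)-2,3-dimethyloxirane-2-carboxylate | C=C1C(=O)O[C@H](/C=C(/C)I)[C@H]1[C@H](OC(=O)[C@]2(C)O[C@H]2C)C[C@@]2(C)O[C@@H]2CC=O
F10 | step 21 | (1R,4Z,6R,7R,8R,10R)-1,10-epoxy-3-hydroxygermacra-4,11(13)-dien-12,6-olid-8-yl (2R,3S)-2,3-dimethyloxirane-2-carboxylate (C3 epimers) | C=C1C(=O)O[C@@H]2/C=C(/C)C(O)C[C@H]3O[C@]3(C)C[C@@H](OC(=O)[C@]3(C)O[C@H]3C)[C@@H]12
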